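What stands in the spring flask at 3.0 d, and which remedy gets more target out of it?

| setting | spring | midnight | flask |
|---|---|---|---|
| starting material | 0.10 M | 0.10 M | 0.10 M |
| reagent | 1.5 equiv | 0.75 equiv | 1.50 equiv |
| free catalyst | 7.7 mol% | 7.7 mol% | 7.7 mol% |
| remark | the very flask that is asked about, followed so far | run made earlier |  |
| time |  |  | 3.0 d |

| run | time / h | target / % |
|---|---|---|
| spring | 5.00 | 18 |
| spring | 8.00 | 28 |
| spring | 10.0 | 34 |
| spring | 15.0 | 45 |
| spring | 25.0 | 59 |
| spring | 40.0 | 68 |
| spring | 60.0 | 70 |
| midnight | 0.500 | 0 |
| midnight | 0.667 | 3 |
| midnight | 1.00 | 0 |
| midnight | 1.50 | 1 |
| midnight | 2.50 | 6 |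
| midnight | 4.00 | 13 |
| midnight | 6.00 | 17 |

(standard deviation of a reading: 1.5 percentage points)

- blue: change nothing and wait 3.0 d more
- amber: at 3.0 d add free catalyst, 100% of the amount charged, then wait 3.0 d
- violet: at 3.0 d add reagent, 100% of the amount charged, then wait 3.0 d
- green: at 3.0 d take out 90% of the target then present, then wait 3.0 d

- target, in percent of the starting material first charged, at 3.0 d
- the remedy with the largest gain of target, or "none" below 2 percentage points (blue / amber / violet / green / none)
- target present, with what was taken out counted in, in percent of the starting material first charged, after violet
- target present, with what was taken out counted in, in percent of the starting material first charged, after green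

- removed target is counted in
- the analysis behind the earlier runs scatters by 1.5 percentage points, standard deviation
- what may be going on: reagent + free catalyst <-> catalyst intermediate A; catalyst intermediate A -> released group + catalyst intermediate B; catalyst intermediate B -> catalyst intermediate C; starting material + catalyst intermediate C <-> catalyst intermediate D; catalyst intermediate D -> free catalyst + target; released group + catalyst intermediate C -> spent catalyst
- additions bring no volume worth counting

I start from the end of the spring curve. Between 40.0 h and 60.0 h the readings of the spring flask move by 2 percentage points, which is slower per hour than over the stretch before. Holding that pace to 3.0 d gives about 71.2%, so I commit to about 70%, or a little more.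

Next I ask what stops the spring flask. By the reading at 60.0 h, about 30.0% of the starting material remains in the spring flask, and the reagent used, at most about 0.0777 M, is less than the 0.150 M charged. I therefore take the stall as catalyst loss.

Each round yields one target and one released group, and the spent catalyst takes back at most 0.00770 M, so c(released group) tracks c(target). Let x be the target fraction. Intermediate C then dies against working in the ratio s·x/(1 − x), where s is a selectivity factor, the death-to-turnover ratio of intermediate C at equal c(released group) and c(starting material). Summing over the run, spent catalyst per starting material charged is s[ln(1/(1 − x)) − x]. Setting this equal to the charge at the plateau gives s = 0.153.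

Violet and green add no catalyst, so on this rule they gain nothing. Amber makes the budget B, the catalyst over s, twice as large, at 1.01. I iterate x = 1 − exp(−(B + x)) from the plateau and get 81.9%, then 83.9%, then 84.2%.

The weak link is s, which rests on one reading. Taking that reading one scatter higher, at 71.5%, with budget 1.08, the same rounds end near 85.5%. The gain I reckon for amber stays above the margin.

The forecast says 71%, amber, 71.5% after violet and 71.5% after green, on the ground that “the stall must be catalyst death”.

The spring flask gives 69.8% at 3.0 d, and amber is the best remedy, gaining 15 points where violet gains 0.24 points; target stands at 70.0% after violet and 70.0% after green, and spent catalyst stands at 99.0% of the catalyst charged at 72.0 h.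

    reagent + free catalyst ⇌ catalyst intermediate A (K = 2.90 L mol⁻¹, k = 40.5 L mol⁻¹ h⁻¹)
    catalyst intermediate A → released group + catalyst intermediate B (k = 6.67 h⁻¹)
    catalyst intermediate B → catalyst intermediate C (k = 6.73 h⁻¹)
    starting material + catalyst intermediate C ⇌ catalyst intermediate D (K = 1.60 L mol⁻¹, k = 73.1 L mol⁻¹ h⁻¹)
    catalyst intermediate D → free catalyst + target (k = 9.93 h⁻¹)
    released group + catalyst intermediate C → spent catalyst (k = 1.86 L mol⁻¹ h⁻¹)

In the neighbour charged with 1.9 mol% of free catalyst, the target stands at 39.5% at 72.0 h, and s then puts spent catalyst at 86.6% of that charge; that neighbour holds 83.8% of its catalyst charge as spent catalyst.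

All runs are simulated for substances that don't exist; scatter was added.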